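The 1,2-dioxolane (O1–O2–C3–C4–C5) carries methyl-bearing quaternary carbons at C3 and C5 on either side of the C4 methylene, so it is cut at C3–C4 and O1–C5 into a ketone-derived silylperoxy ketal and a 2-methyl-1-alkene. One cationic [3+2] annulation under a confined chiral counteranion forms both bonds, the ring and both stereocentres. Its precursors are racemic 3-methoxy-3-[(triethylsilyl)peroxy]butyl acetate (C3 becomes planar on ionisation) and 2-methyldeca-1,9-diene, whose monosubstituted alkene is later homologated by cross-metathesis and Julia–Kocienski olefination to the (7E,9E,12Z)-triene; the acetoxyethyl arm is finally oxidised to the acetic acid.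

Key step: step 4

Assumptions and remarks on the chemistry
- Numbering: ring O1–O2–C3–C4–C5; side chain C1′ (on C5) to C15′.
- Configuration: the target is (3R,5S), with the two ring methyl groups trans. The same spatial arrangement is (3S,5S) in the acetate and alcohol series, because the C3 arm there ranks below C4 in the CIP sequence. The chain length (15 carbons) and both centres were checked against the target; no structure needed changing.
- The sense of induction by the chiral anion cannot be predicted. The catalyst antipode that leads to (3S,5S)-8 is chosen after screening both.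
- The acetate is kept as spectator group on purpose. An ester oxygen is too electron-poor to intercept the C5 cation, whereas an ether or silyl ether there could close a tetrahydropyran. Its carbonyl oxygen does stand 1,3 to C3 and can reach the peroxycarbenium ion reversibly through a six-membered acyloxonium ion; this is treated as a dormant state. The catalyst is therefore charged pre-silylated with the same Et3Si group, so that no free Brønsted acid meets the 2-methyl-1-alkene and silyl exchange is degenerate.
- Peroxides 2, 3 and all dioxolanes are handled cold, shielded and on modest scale; none is distilled.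

Step 1
Reactants: 1 3-methylbut-3-en-1-yl acetate
Product: 2 3-hydroperoxy-3-methoxybutyl acetate (racemic)
Conditions: O3/O2, MeOH–CH2Cl2 (1:1), −78 °C; N2 purge; concentrate below 20 °C, crude used at once
Reagents that add atoms: ozone, [O-][O+]=O; methanol, CO
Why: Criegee ozonolysis in methanol: the primary ozonide of the 1,1-disubstituted alkene fragments to formaldehyde and the ketone O-oxide, which methanol traps as the α-methoxy hydroperoxide, while the acetate is inert and the racemic ketal carbon is immaterial because it is ionised later.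

Step 2
Reactants: 2 3-hydroperoxy-3-methoxybutyl acetate
Product: 3 3-methoxy-3-[(triethylsilyl)peroxy]butyl acetate (racemic)
Conditions: Et3SiCl, imidazole, DMAP (cat.), DMF, 0 °C
Reagents that add atoms: chlorotriethylsilane, CC[Si](Cl)(CC)CC
Why: Silylation of the hydroperoxide oxygen by the silyl chloride–imidazole couple (nucleophilic substitution at silicon) is fast at 0 °C and leaves the ketal and the ester untouched.

Step 3
Reactants: 4 3-chloro-2-methylprop-1-ene; 5 7-bromohept-1-ene
Product: 7 2-methyldeca-1,9-diene, via 2-methylallylmagnesium chloride 6 (not isolated)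
Conditions: Mg turnings, THF, 0 °C (slow addition of 4); then 5, Li2CuCl4 (2 mol %), THF, −10 °C to rt
Reagents that add atoms: none
Why: Grignard formation followed by copper-catalysed sp3–sp3 cross-coupling with the primary bromide, in which the symmetric methallyl unit gives the same diene from either allylic terminus and the terminal alkene of 5 is a spectator.

Step 4
Reactants: 3 3-methoxy-3-[(triethylsilyl)peroxy]butyl acetate; 7 2-methyldeca-1,9-diene
Product: 8 2-[(3S,5S)-3,5-dimethyl-5-(oct-7-en-1-yl)-1,2-dioxolan-3-yl]ethyl acetate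
Conditions: chiral BINOL-derived imidodiphosphorimidate (IDPi) acid (5 mol %), pre-silylated with triethyl(2-methylallyl)silane (10 mol %); 7 (1.5 equiv), methylcyclohexane–CH2Cl2, 4 Å molecular sieves, −78 °C; Et3N quench
Reagents that add atoms: none
Why: Proposed new method: the triethylsilylium–imidodiphosphorimidate pair removes methoxide from 3 (as Et3SiOMe) and leaves the planar C3 peroxycarbenium ion inside the confined chiral anion; the CH2 terminus of the 2-methyl-1-alkene of 7 then adds in the Markovnikov sense (C3–C4 bond) and the distal, silylated peroxy oxygen O1 collapses onto the tertiary C5 cation (O1–C5 bond), the silylperoxonium ion so formed returning Et3Si+ to the anion and closing the catalytic cycle. The closest known chemistry is the racemic SnCl4- or TiCl4-promoted [3+2] annulation of triethylsilylperoxy ketals with alkenes and, for the asymmetric element, silylium–chiral-counteranion catalysis of nucleophile additions to oxocarbenium ions, where such confined anions tell a methyl group from a longer alkyl group. The 1,2-dioxolane ring closes in the second event, by capture of the C5 carbenium ion by O1 through a five-membered transition state (cation–nucleophile collapse after the C–C bond, not a concerted cycloaddition). C3 is fixed in the C–C bond formation by anion-controlled choice between the two faces of the peroxycarbenium ion (CH3 against CH2CH2OAc), and C5 in the closure, where the anion and at best a small steric preference for the long chain trans to the acetoxyethyl arm (ring methyls trans) operate; any cis isomer is removed by chromatography. The step needs chemoselectivity for the 1,1-disubstituted alkene, secured by its far higher nucleophilicity and its tertiary cation compared with the monosubstituted C9=C10 alkene of 7, and it needs the cation to be trapped only by O1, secured by the electron-poor ester oxygen of the acetate.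

Step 5
Reactants: 8 2-[(3S,5S)-3,5-dimethyl-5-(oct-7-en-1-yl)-1,2-dioxolan-3-yl]ethyl acetate
Product: 9 2-[(3S,5S)-3,5-dimethyl-5-[(7E)-9-oxonon-7-en-1-yl]-1,2-dioxolan-3-yl]ethyl acetate
Conditions: (E)-crotonaldehyde (5 equiv), second-generation Hoveyda–Grubbs catalyst (3 mol %), CH2Cl2, 40 °C
Reagents that add atoms: (E)-but-2-enal, C/C=C/C=O
Why: Olefin cross-metathesis of the terminal alkene with excess crotonaldehyde should give the (E)-enal under thermodynamic control with loss of propene, the di-tertiary dialkyl peroxide (no α-hydrogen) and the acetate being inert toward the ruthenium alkylidene.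

Step 6
Reactants: 10 (3Z)-hex-3-en-1-ol
Product: 11 5-[(3Z)-hex-3-en-1-ylsulfanyl]-1-phenyl-1H-tetrazole
Conditions: 1-phenyl-1H-tetrazole-5-thiol, PPh3, DIAD, THF, 0 °C to rt
Reagents that add atoms: 1-phenyl-1H-tetrazole-5-thiol, Sc1nnnn1-c1ccccc1
Why: Mitsunobu thioetherification of the primary alcohol with the acidic heteroaryl thiol proceeds by SN2 displacement of the oxyphosphonium group and does not touch the Z-alkene.

Step 7
Reactants: 11 5-[(3Z)-hex-3-en-1-ylsulfanyl]-1-phenyl-1H-tetrazole
Product: 13 5-[(3Z)-hex-3-en-1-ylsulfonyl]-1-phenyl-1H-tetrazole, via sulfoxide 12 (not isolated)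
Conditions: (NH4)6Mo7O24·4H2O (10 mol %), 30% aq. H2O2, EtOH, 0 °C to rt
Reagents that add atoms: hydrogen peroxide, OO
Why: Molybdate-catalysed hydrogen peroxide oxidation takes sulfur through the sulfoxide to the sulfone and is chemoselective over the isolated, unactivated Z-alkene.

Step 8
Reactants: 13 5-[(3Z)-hex-3-en-1-ylsulfonyl]-1-phenyl-1H-tetrazole; 9 2-[(3S,5S)-3,5-dimethyl-5-[(7E)-9-oxonon-7-en-1-yl]-1,2-dioxolan-3-yl]ethyl acetate
Product: 15 2-[(3S,5S)-3,5-dimethyl-5-[(7E,9E,12Z)-pentadeca-7,9,12-trien-1-yl]-1,2-dioxolan-3-yl]ethyl acetate, via potassium sulfonyl carbanion 14 (not isolated)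
Conditions: KN(SiMe3)2 (1.2 equiv), 13 (1.3 equiv), DME, −78 °C, 20 min; then 9, −78 to −20 °C; aq. NH4Cl
Reagents that add atoms: none
Why: Julia–Kocienski olefination: the metalated phenyltetrazolyl sulfone adds to the enal at −78 °C and Smiles rearrangement with loss of SO2 and tetrazololate delivers the C9′=C10′ alkene, for which the potassium/DME combination and the conjugated aldehyde favour the E isomer, while the aldehyde outcompetes the acetate for the stabilised carbanion.

Step 9
Reactants: 15 2-[(3S,5S)-3,5-dimethyl-5-[(7E,9E,12Z)-pentadeca-7,9,12-trien-1-yl]-1,2-dioxolan-3-yl]ethyl acetate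
Product: 16 2-[(3S,5S)-3,5-dimethyl-5-[(7E,9E,12Z)-pentadeca-7,9,12-trien-1-yl]-1,2-dioxolan-3-yl]ethan-1-ol
Conditions: K2CO3 (0.3 equiv), MeOH, 0 °C to rt, argon
Reagents that add atoms: none
Why: Carbonate-catalysed transesterification (Zemplén-type methanolysis) removes the primary acetate under conditions too mild to deprotonate the doubly allylic C11′ methylene or to open the α-hydrogen-free peroxide.

Step 10
Reactants: 16 2-[(3S,5S)-3,5-dimethyl-5-[(7E,9E,12Z)-pentadeca-7,9,12-trien-1-yl]-1,2-dioxolan-3-yl]ethan-1-ol
Product: 18 2-[(3R,5S)-3,5-dimethyl-5-[(7E,9E,12Z)-pentadeca-7,9,12-trien-1-yl]-1,2-dioxolan-3-yl]acetic acid, via dioxolanylacetaldehyde 17 (not isolated)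
Conditions: TEMPO (20 mol %), PhI(OAc)2 (2.5 equiv), MeCN–pH 7 aqueous phosphate buffer, 0 °C to rt, dark, argon
Reagents that add atoms: water, O
Why: Oxoammonium (TEMPO/PhI(OAc)2) oxidation converts the primary alcohol into the aldehyde and, through its hydrate in the aqueous medium, into the acid, with selectivity for the alcohol over alkenes and peroxide and without risk to the two quaternary stereocentres.

Compound list
1 | 3-methylbut-3-en-1-yl acetate | C=C(C)CCOC(C)=O | starting material
2 | 3-hydroperoxy-3-methoxybutyl acetate (racemic) | COC(C)(CCOC(C)=O)OO | intermediate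
3 | 3-methoxy-3-[(triethylsilyl)peroxy]butyl acetate (racemic) | COC(C)(CCOC(C)=O)OO[Si](CC)(CC)CC | intermediate
4 | 3-chloro-2-methylprop-1-ene | C=C(C)CCl | starting material
5 | 7-bromohept-1-ene | C=CCCCCCBr | starting material
6 | (2-methylprop-2-en-1-yl)magnesium chloride | C=C(C)C[Mg]Cl | intermediate (not isolated)
7 | 2-methyldeca-1,9-diene | C=C(C)CCCCCCC=C | intermediate
8 | 2-[(3S,5S)-3,5-dimethyl-5-(oct-7-en-1-yl)-1,2-dioxolan-3-yl]ethyl acetate | C=CCCCCCC[C@@]1(C)C[C@](C)(CCOC(C)=O)OO1 | intermediate
9 | 2-[(3S,5S)-3,5-dimethyl-5-[(7E)-9-oxonon-7-en-1-yl]-1,2-dioxolan-3-yl]ethyl acetate | O=C/C=C/CCCCCC[C@@]1(C)C[C@](C)(CCOC(C)=O)OO1 | intermediate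
10 | (3Z)-hex-3-en-1-ol | CC/C=C\CCO | starting material
11 | 5-[(3Z)-hex-3-en-1-ylsulfanyl]-1-phenyl-1H-tetrazole | CC/C=C\CCSc1nnnn1-c1ccccc1 | intermediate
12 | 5-[(3Z)-hex-3-ene-1-sulfinyl]-1-phenyl-1H-tetrazole (racemic at sulfur) | CC/C=C\CCS(=O)c1nnnn1-c1ccccc1 | intermediate (not isolated)
13 | 5-[(3Z)-hex-3-en-1-ylsulfonyl]-1-phenyl-1H-tetrazole | CC/C=C\CCS(=O)(=O)c1nnnn1-c1ccccc1 | intermediate
14 | potassium (3Z)-1-[(1-phenyl-1H-tetrazol-5-yl)sulfonyl]hex-3-en-1-ide | [K+].CC/C=C\C[CH-]S(=O)(=O)c1nnnn1-c1ccccc1 | intermediate (not isolated)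
15 | 2-[(3S,5S)-3,5-dimethyl-5-[(7E,9E,12Z)-pentadeca-7,9,12-trien-1-yl]-1,2-dioxolan-3-yl]ethyl acetate | CC/C=C\C/C=C/C=C/CCCCCC[C@@]1(C)C[C@](C)(CCOC(C)=O)OO1 | intermediate
16 | 2-[(3S,5S)-3,5-dimethyl-5-[(7E,9E,12Z)-pentadeca-7,9,12-trien-1-yl]-1,2-dioxolan-3-yl]ethan-1-ol | CC/C=C\C/C=C/C=C/CCCCCC[C@@]1(C)C[C@](C)(CCO)OO1 | intermediate
17 | 2-[(3R,5S)-3,5-dimethyl-5-[(7E,9E,12Z)-pentadeca-7,9,12-trien-1-yl]-1,2-dioxolan-3-yl]acetaldehyde | CC/C=C\C/C=C/C=C/CCCCCC[C@@]1(C)C[C@](C)(CC=O)OO1 | intermediate (not isolated)
18 | 2-[(3R,5S)-3,5-dimethyl-5-[(7E,9E,12Z)-pentadeca-7,9,12-trien-1-yl]-1,2-dioxolan-3-yl]acetic acid | CC/C=C\C/C=C/C=C/CCCCCC[C@@]1(C)C[C@](C)(CC(=O)O)OO1 | target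

Total step count: 10
Longest linear sequence: 7 steps (steps 1, 2, 4, 5, 8, 9, 10; from 1 to 18)

Steps most likely to fail

1. Step 4 (Proposed new method). The anion may fail to discriminate the two faces of the peroxycarbenium ion, and the closure may be stereorandom at C5. The silylium may also be held back by the Lewis-basic ester and by Et3SiOMe, or the tertiary cation may lose a proton instead of closing. Fallback in known chemistry, setting out from 3 and 7 and returning at 8: the racemic annulation promoted by SnCl4 (CH2Cl2, −78 °C) should give 2-[3,5-dimethyl-5-(oct-7-en-1-yl)-1,2-dioxolan-3-yl]ethyl acetate F1 as the mixture of racemic cis and trans isomers. Preparative supercritical-fluid chromatography on a polysaccharide chiral stationary phase, after silica pre-separation of the diastereomers where possible, would then deliver the (3S,5S) isomer, which is 8.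

2. Step 8. E-selectivity at the new C9′=C10′ bond may erode, the metalated sulfone may self-condense before it meets the aldehyde, or the carbanion may attack the acetate. The fallback sets out from 8 and 10, returns at 15, and replaces steps 5 to 8 by an alkenyl–alkenyl coupling at C8′–C9′. Cross-metathesis of 8 with vinylboronic acid pinacol ester (second-generation Hoveyda–Grubbs catalyst, CH2Cl2, 40 °C) should give 2-[(3S,5S)-3,5-dimethyl-5-[(7E)-8-(4,4,5,5-tetramethyl-1,3,2-dioxaborolan-2-yl)oct-7-en-1-yl]-1,2-dioxolan-3-yl]ethyl acetate F2. In parallel, Dess–Martin oxidation of 10 (NaHCO3, CH2Cl2, 0 °C) gives (3Z)-hex-3-enal F3, used cold at once. Takai iodo-olefination of F3 (CrCl2, CHI3, THF, 0 °C) gives (1E,4Z)-1-iodohepta-1,4-diene F4. Suzuki–Miyaura coupling of F2 with F4 (Pd(PPh3)4, aq. K3PO4, THF, rt) proceeds with retention of both alkene geometries and should give 15.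

3. Step 10. The oxidant may damage the skipped triene (attack at the doubly allylic C11′ or on the diene), or β-elimination at the β-peroxy aldehyde stage may open the peroxide ring. The fallback sets out from 8, returns at 18, and moves the oxidation ahead of the triene so that the polyene only meets a saponification. Methanolysis of 8 (K2CO3, MeOH) gives 2-[(3S,5S)-3,5-dimethyl-5-(oct-7-en-1-yl)-1,2-dioxolan-3-yl]ethan-1-ol F5. TEMPO/PhI(OAc)2 oxidation in MeCN–H2O gives 2-[(3R,5S)-3,5-dimethyl-5-(oct-7-en-1-yl)-1,2-dioxolan-3-yl]acetic acid F6. Esterification with Me3SiCHN2 (MeOH–toluene) gives methyl 2-[(3R,5S)-3,5-dimethyl-5-(oct-7-en-1-yl)-1,2-dioxolan-3-yl]acetate F7. Cross-metathesis with crotonaldehyde as in step 5 gives methyl 2-[(3R,5S)-3,5-dimethyl-5-[(7E)-9-oxonon-7-en-1-yl]-1,2-dioxolan-3-yl]acetate F8. Julia–Kocienski olefination with 13 as in step 8 gives methyl 2-[(3R,5S)-3,5-dimethyl-5-[(7E,9E,12Z)-pentadeca-7,9,12-trien-1-yl]-1,2-dioxolan-3-yl]acetate F9. Saponification (LiOH, THF–H2O, 0 °C, then mild acidification) gives 18.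

Further compounds
F1 | step 4 | 2-[3,5-dimethyl-5-(oct-7-en-1-yl)-1,2-dioxolan-3-yl]ethyl acetate, mixture of racemic cis and trans isomers | C=CCCCCCCC1(C)CC(C)(CCOC(C)=O)OO1
F2 | step 8 | 2-[(3S,5S)-3,5-dimethyl-5-[(7E)-8-(4,4,5,5-tetramethyl-1,3,2-dioxaborolan-2-yl)oct-7-en-1-yl]-1,2-dioxolan-3-yl]ethyl acetate | CC1(C)OB(/C=C/CCCCCC[C@@]2(C)C[C@](C)(CCOC(C)=O)OO2)OC1(C)C
F3 | step 8 | (3Z)-hex-3-enal | CC/C=C\CC=O
F4 | step 8 | (1E,4Z)-1-iodohepta-1,4-diene | CC/C=C\C/C=C/I
F5 | step 10 | 2-[(3S,5S)-3,5-dimethyl-5-(oct-7-en-1-yl)-1,2-dioxolan-3-yl]ethan-1-ol | C=CCCCCCC[C@@]1(C)C[C@](C)(CCO)OO1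
F6 | step 10 | 2-[(3R,5S)-3,5-dimethyl-5-(oct-7-en-1-yl)-1,2-dioxolan-3-yl]acetic acid | C=CCCCCCC[C@@]1(C)C[C@](C)(CC(=O)O)OO1
F7 | step 10 | methyl 2-[(3R,5S)-3,5-dimethyl-5-(oct-7-en-1-yl)-1,2-dioxolan-3-yl]acetate | C=CCCCCCC[C@@]1(C)C[C@](C)(CC(=O)OC)OO1
F8 | step 10 | methyl 2-[(3R,5S)-3,5-dimethyl-5-[(7E)-9-oxonon-7-en-1-yl]-1,2-dioxolan-3-yl]acetate | O=C/C=C/CCCCCC[C@@]1(C)C[C@](C)(CC(=O)OC)OO1
F9 | step 10 | methyl 2-[(3R,5S)-3,5-dimethyl-5-[(7E,9E,12Z)-pentadeca-7,9,12-trien-1-yl]-1,2-dioxolan-3-yl]acetate | CC/C=C\C/C=C/C=C/CCCCCC[C@@]1(C)C[C@](C)(CC(=O)OC)OO1
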